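**Retrosynthetic overview**
- The target's 5-OH is removed to give 6,7,8,4'-tetramethoxyflavone; forward, a C4-carbonyl-directed C5–H hydroxylation is the last step.
- The flavone is opened at O1–C8a to a 1-(2-bromoaryl)-1,3-dione; forward, enolate O-arylation closes the pyranone.
- The dione is cut at C3–C4 into the acyl anion (carbene Breslow intermediate) of 2-bromo-3,4,5-trimethoxybenzaldehyde and the α-carbon of 4-methoxyphenacyl bromide, two natively electrophilic carbons.
- The bromoaldehyde comes from 3,4,5-trimethoxybenzaldehyde by ring bromination.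
- Ring order: both benzene rings are bought; the pyranone is the only ring formed, in the same pot as the key C–C bond.

Assumption: the target (5-hydroxy-6,7,8,4'-tetramethoxyflavone) has no stereocentre, so "single enantiomer" means the achiral compound itself.

**Step 1**
Reactants: 1 3,4,5-trimethoxybenzaldehyde
Product: 2 2-bromo-3,4,5-trimethoxybenzaldehyde
Conditions: NBS (1.1 equiv), CHCl3, reflux
Reagents that add atoms: N-bromosuccinimide, O=C1CCC(=O)N1Br
Why: Electrophilic aromatic bromination; the two equivalent free positions are each ortho and para to a methoxy group, so mono-bromination gives one product, and no stereocentre is formed.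

**Step 2**
Reactants: 2 2-bromo-3,4,5-trimethoxybenzaldehyde; 3 2-bromo-1-(4-methoxyphenyl)ethan-1-one
Product: 5 6,7,8-trimethoxy-2-(4-methoxyphenyl)-4H-chromen-4-one, via diketone 4 (not isolated)
Conditions: 2 (1.2 equiv), 2-mesityl-6,7-dihydro-5H-pyrrolo[2,1-c][1,2,4]triazol-2-ium chloride (20 mol %), K2CO3 (3 equiv), THF, 23 °C, 3 added over 6 h; then DMF, CuI (10 mol %), 100 °C
Reagents that add atoms: none
Why: Proposed new method: the triazolylidene adds to aldehyde 2 to give the Breslow intermediate, an acyl anion equivalent that displaces bromide from the α-carbon of 3 (SN2, or single-electron transfer then radical recombination), and collapse of the adduct releases the carbene and dione 4, which is held as its potassium enolate while slow addition of 3 over heterogeneous K2CO3 limits carbene alkylation and Darzens condensation; the closest known reaction types are the carbene-catalysed intramolecular SN2 acylation of aldehyde-tethered sulfonates to chromanones and the carbene-catalysed coupling of aryl aldehydes with activated alkyl bromides; the second stage is a known intramolecular Ullmann-type O-arylation of 1-(2-bromoaryl)-1,3-dione enolates, which can only close the six-membered pyranone, and no stereocentre is formed.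

**Step 3**
Reactants: 5 6,7,8-trimethoxy-2-(4-methoxyphenyl)-4H-chromen-4-one
Product: 7 5-hydroxy-6,7,8-trimethoxy-2-(4-methoxyphenyl)-4H-chromen-4-one, via aryl trifluoroacetate 6 (not isolated)
Conditions: [RuCl2(p-cymene)]2 (5 mol %), PhI(OCOCF3)2 (1.5 equiv), TFA/TFAA (4:1), 60 °C; then H2O, rt
Reagents that add atoms: [bis(trifluoroacetoxy)iodo]benzene, FC(F)(F)C(=O)OI(OC(=O)C(F)(F)F)c1ccccc1
Why: Ru(II)-catalysed ketone-directed ortho C–H oxygenation, a reaction type demonstrated at C5 of flavones; the C4 carbonyl can form a five-membered ruthenacycle only at C5–H, the sole A-ring C–H, oxidation by the iodine(III) reagent and C–O reductive elimination give the aryl trifluoroacetate, which hydrolyses on work-up, and no stereocentre is formed.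

**Compound list**
1 | 3,4,5-trimethoxybenzaldehyde | COc1cc(C=O)cc(OC)c1OC | starting material
2 | 2-bromo-3,4,5-trimethoxybenzaldehyde | COc1cc(C=O)c(Br)c(OC)c1OC | intermediate
3 | 2-bromo-1-(4-methoxyphenyl)ethan-1-one | COc1ccc(C(=O)CBr)cc1 | starting material
4 | 1-(2-bromo-3,4,5-trimethoxyphenyl)-3-(4-methoxyphenyl)propane-1,3-dione | COc1ccc(C(=O)CC(=O)c2cc(OC)c(OC)c(OC)c2Br)cc1 | intermediate
5 | 6,7,8-trimethoxy-2-(4-methoxyphenyl)-4H-chromen-4-one | COc1ccc(-c2cc(=O)c3cc(OC)c(OC)c(OC)c3o2)cc1 | intermediate
6 | 6,7,8-trimethoxy-2-(4-methoxyphenyl)-4-oxo-4H-chromen-5-yl trifluoroacetate | COc1ccc(-c2cc(=O)c3c(OC(=O)C(F)(F)F)c(OC)c(OC)c(OC)c3o2)cc1 | intermediate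
7 | 5-hydroxy-6,7,8-trimethoxy-2-(4-methoxyphenyl)-4H-chromen-4-one | COc1ccc(-c2cc(=O)c3c(O)c(OC)c(OC)c(OC)c3o2)cc1 | target

**Totals**
Total step count: 3. Longest linear sequence: 3 (1 → 2 → 5 → 7; compound 3 enters in step 2).

**Steps most likely to fail, with fallbacks**

Step 2 is the most likely to fail, because the carbene can be alkylated by 3 and 3 can undergo Darzens condensation with 2. The fallback sets out from 2 and uses a stoichiometric acyl anion of the B-ring aldehyde instead. Corey–Chaykovsky methylenation of 2 (Me3S+ I−, KOtBu, DMSO/THF) gives rac-2-(2-bromo-3,4,5-trimethoxyphenyl)oxirane F1. Separately, 4-methoxybenzaldehyde and propane-1,3-dithiol (BF3·OEt2) give 2-(4-methoxyphenyl)-1,3-dithiane F2. Lithiated F2 (n-BuLi, THF, −30 °C) opens F1 at its terminal carbon to give rac-1-(2-bromo-3,4,5-trimethoxyphenyl)-2-[2-(4-methoxyphenyl)-1,3-dithian-2-yl]ethan-1-ol F3. Dithiane hydrolysis (MeI, CaCO3, MeCN/H2O) gives rac-3-(2-bromo-3,4,5-trimethoxyphenyl)-3-hydroxy-1-(4-methoxyphenyl)propan-1-one F4. Dess–Martin oxidation of F4 then gives dione 4, where the fallback comes back to the route; 4 is closed to 5 with K2CO3, CuI, DMF, 100 °C as in the second stage of step 2.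

Step 3 is the next most likely to fail, because the iodine(III) oxidant in acid may attack the electron-rich rings instead of serving the ruthenacycle. The fallback sets out from 5. NBS (MeCN, rt) brominates the only free A-ring position, which is ortho and para to methoxy groups exactly as in step 1, to give 5-bromo-6,7,8-trimethoxy-2-(4-methoxyphenyl)-4H-chromen-4-one F5. Pd-catalysed hydroxylation of F5 (Pd2(dba)3, tBuXPhos, KOH, dioxane/H2O, 90 °C, then HCl) gives 7, where it comes back to the route. Any pyranone opened by hydroxide recloses to the same flavone on acidification, because the resulting 2,6-dihydroxyaryl unit is symmetric.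

Step 1 is the least risky, but could give over-bromination or stall on the deactivated aldehyde. The fallback sets out from 1. NaBH4 (MeOH, 0 °C) gives (3,4,5-trimethoxyphenyl)methanol F6. NBS (MeCN, 0 °C) brominates this more electron-rich ring to give (2-bromo-3,4,5-trimethoxyphenyl)methanol F7. MnO2 (CH2Cl2, rt) oxidises F7 to 2, where it comes back to the route.

**Further compounds**
F1 | step 2 | rac-2-(2-bromo-3,4,5-trimethoxyphenyl)oxirane | COc1cc(C2CO2)c(Br)c(OC)c1OC
F2 | step 2 | 2-(4-methoxyphenyl)-1,3-dithiane | COc1ccc(C2SCCCS2)cc1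
F3 | step 2 | rac-1-(2-bromo-3,4,5-trimethoxyphenyl)-2-[2-(4-methoxyphenyl)-1,3-dithian-2-yl]ethan-1-ol | COc1ccc(C2(CC(O)c3cc(OC)c(OC)c(OC)c3Br)SCCCS2)cc1
F4 | step 2 | rac-3-(2-bromo-3,4,5-trimethoxyphenyl)-3-hydroxy-1-(4-methoxyphenyl)propan-1-one | COc1ccc(C(=O)CC(O)c2cc(OC)c(OC)c(OC)c2Br)cc1
F5 | step 3 | 5-bromo-6,7,8-trimethoxy-2-(4-methoxyphenyl)-4H-chromen-4-one | COc1ccc(-c2cc(=O)c3c(Br)c(OC)c(OC)c(OC)c3o2)cc1
F6 | step 1 | (3,4,5-trimethoxyphenyl)methanol | COc1cc(CO)cc(OC)c1OC
F7 | step 1 | (2-bromo-3,4,5-trimethoxyphenyl)methanol | COc1cc(CO)c(Br)c(OC)c1OC
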